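Everything rests on removing ring B, the resorcinol fused to the seven-membered carbocycle through C-f (attached to C-b, the ring-fusion CH of the 4-hydroxyphenyl dihydrofuran) and C-k (attached to C-c, the CH carrying a 2,4-dihydroxyphenyl group). Its oxygens on C-h and C-j are meta and C-g and C-i are bare CH, so the ring can be grown in one operation on the C-f=C-k cycloheptene double bond: Wolff rearrangement of a diazomethyl ketone on C-f and capture of the vinylketene by ethoxyacetylene form four C–C bonds and the arene. The precursor is that cycloheptenyl diazomethyl ketone, already carrying both trans-dihydrofurans, all five stereocentres and every phenol as methyl ether.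

Key step: step 24

Labels. Ring A is the central benzene; its carbons are C-p (bears the oxygen of dihydrofuran 1), C-q (bears H), C-r (bears the oxygen of dihydrofuran 2), C-s (bonded to C-d), C-t (bonded to the benzylic CH2) and C-u (bonded to C-b). Dihydrofuran 1 is C-p–O–C-a–C-b–C-u, with the 4-oxygenated phenyl group on C-a. Dihydrofuran 2 is C-r–O–C-e–C-d–C-s, with the 2,4-dioxygenated phenyl group on C-e and the 3,5-dioxygenated phenyl group on C-d. C-c is the CH with the second 2,4-dioxygenated phenyl group. Ring B consists of C-f (on C-b), C-g (CH), C-h (C–O), C-i (CH), C-j (C–O) and C-k (on C-c). The target 50 is C-a R, C-b R, C-c R, C-d S, C-e S. "As in 50" means the same spatial arrangement, whatever the descriptor becomes.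

Remark (assumption). The enantiomer of Rh2(PTAD)4 that gives 14 as drawn is used in step 8. The sense of induction of Rh2(S-PTTL)4 in step 11 is taken to be the one that gives 21 as drawn; if it proves opposite on this substrate, the mirror-image catalyst is used. Phenols are carried as methyl ethers because these survive the organolithium, carbenoid and metathesis steps.

Step 1
Reactants: 1 3,5-dihydroxybenzyl alcohol; 2 4-methoxybenzyl chloride
Product: 3 [3,5-bis(4-methoxybenzyloxy)phenyl]methanol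
Conditions: 2 (2.2 equiv in all), K2CO3, DMF, 60 °C
Reagents that add atoms: 4-methoxybenzyl chloride (second equivalent of 2), COc1ccc(CCl)cc1
Why: Williamson etherification, in which carbonate deprotonates only the two phenols, so both should be benzylated by the two equivalents of 2 while the benzylic alcohol stays free.

Step 2
Reactants: 3 [3,5-bis(4-methoxybenzyloxy)phenyl]methanol
Product: 4 triisopropylsilyl ether of 3
Conditions: i-Pr3SiCl, imidazole, DMF, 23 °C
Reagents that add atoms: triisopropylsilyl chloride, CC(C)[Si](Cl)(C(C)C)C(C)C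
Why: Silylation of the primary alcohol removes the only acidic proton, and the bulky silyl group should resist O-to-C migration in the ortho-lithiated intermediates of steps 4 and 9.

Step 3
Reactants: 4 triisopropylsilyl ether of 3
Product: 5 2,6-dibromide of 4
Conditions: NBS (2.05 equiv), MeCN, 0 °C
Reagents that add atoms: N-bromosuccinimide, O=C1CCC(=O)N1Br
Why: Electrophilic aromatic bromination should take the two equivalent positions that are para to one ether oxygen and ortho to the other, ahead of the crowded site between the oxygens and of the less activated anisole rings.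

Step 4
Reactants: 5 2,6-dibromide of 4; 6 3,5-dimethoxybenzoyl chloride
Product: 8 bromo diaryl ketone, via aryllithium 7 (not isolated)
Conditions: n-BuLi (1.0 equiv), THF, −78 °C; then cannulation into 6 (1.5 equiv), THF, −78 °C
Reagents that add atoms: none
Why: Bromine–lithium exchange of one of two equivalent bromides followed by acylation of the aryllithium, where inverse addition and the two ortho substituents should stop the reaction at the ketone.

Step 5
Reactants: 8 bromo diaryl ketone
Product: 9 ortho-hydroxy ketone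
Conditions: MgBr2·OEt2, Me2S, CH2Cl2, 23 °C
Reagents that add atoms: none
Why: Chelation-controlled ether cleavage, in which magnesium held between the ketone and the ortho ether oxygen should activate only that 4-methoxybenzyl group for removal by bromide and dimethyl sulfide.

Step 6
Reactants: 9 ortho-hydroxy ketone; 10 2,4-dimethoxybenzyl alcohol
Product: 11 2,4-dimethoxybenzyl ether ketone
Conditions: PPh3, DIAD, THF, 0 → 23 °C
Reagents that add atoms: none
Why: Mitsunobu etherification of the phenol, which avoids the unstable 2,4-dimethoxybenzyl halides.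

Step 7
Reactants: 11 2,4-dimethoxybenzyl ether ketone
Product: 12 hydrazone of 11
Conditions: N2H4·H2O (30 equiv), n-BuOH, 110 °C
Reagents that add atoms: hydrazine, NN
Why: Condensation of the ketone with excess hydrazine should give the N-unsubstituted hydrazone, the high temperature making up for the two ortho substituents.

Step 8
Reactants: 12 hydrazone of 11
Product: 15 trans-dihydrobenzofuran bromide, via diaryldiazomethane 13 (not isolated), via cis-dihydrobenzofuran 14 (not isolated)
Conditions: MnO2, CH2Cl2, 0 °C, filtration; Rh2(PTAD)4 (1 mol %, the enantiomer that delivers 14), CH2Cl2, 0 → 23 °C; then camphorsulfonic acid (20 mol %), 23 °C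
Reagents that add atoms: none
Why: MnO2 dehydrogenates the hydrazone to 13, whose donor/donor rhodium carbene should undergo intramolecular 1,5 C–H insertion into the benzylic methylene of the adjacent 2,4-dimethoxybenzyl ether to give cis 14 with the catalyst fixing C-d, after which mild acid ionises the C-e–O bond reversibly (a 2,4-dimethoxybenzylic cation) so that C-e alone equilibrates to the trans ring while the primary 4-methoxybenzyl ether is untouched.

Step 9
Reactants: 15 trans-dihydrobenzofuran bromide; 16 dimethyl oxalate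
Product: 18 aryl glyoxylate, via aryllithium 17 (not isolated)
Conditions: n-BuLi, THF, −78 °C; then cannulation into 16 (3 equiv), THF, −78 °C
Reagents that add atoms: none
Why: Bromine–lithium exchange and acylation of the aryllithium by inverse addition to excess oxalate should give the α-keto ester without double addition.

Step 10
Reactants: 18 aryl glyoxylate
Product: 20 aryldiazoacetate, via tosylhydrazone 19 (not isolated)
Conditions: TsNHNH2, toluene, 80 °C; then DBU, CH2Cl2, 23 °C
Reagents that add atoms: p-toluenesulfonyl hydrazide, Cc1ccc(cc1)S(=O)(=O)NN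
Why: The ketone carbonyl of the α-keto ester condenses with the sulfonyl hydrazide and base then expels sulfinate (Bamford–Stevens-type diazo formation).

Step 11
Reactants: 20 aryldiazoacetate
Product: 22 trans bis(dihydrofuran) methyl ester, via cis ester 21 (not isolated)
Conditions: Rh2(S-PTTL)4 (2 mol %), toluene, −60 °C; then NaOMe, MeOH, 23 °C
Reagents that add atoms: none
Why: The donor/acceptor rhodium carbene should insert into the benzylic C–H of the neighbouring 4-methoxybenzyl ether (intramolecular 1,5 C–H insertion) to give the cis ester with the catalyst fixing C-a, and methoxide then epimerises C-b through the ester enolate to the more stable trans ring.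

Step 12
Reactants: 22 trans bis(dihydrofuran) methyl ester
Product: 24 alkyne, via aldehyde 23 (not isolated)
Conditions: i-Bu2AlH, CH2Cl2, −78 °C; then MeOH, K2CO3, dimethyl (1-diazo-2-oxopropyl)phosphonate, 23 °C
Reagents that add atoms: dimethyl (1-diazo-2-oxopropyl)phosphonate, COP(=O)(OC)C(=[N+]=[N-])C(C)=O
Why: Partial reduction to the aluminium hemiacetal and Ohira–Bestmann (Seyferth–Gilbert) homologation of the aldehyde released in methanol, C-b remaining in its thermodynamically preferred trans arrangement under the basic conditions.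

Step 13
Reactants: 24 alkyne
Product: 26 2-bromoalkene, via alkenylalane 25 (not isolated)
Conditions: NiCl2(dppp) (3 mol %), i-Bu2AlH, THF, 0 → 23 °C; then NBS, 0 °C
Reagents that add atoms: N-bromosuccinimide, O=C1CCC(=O)N1Br
Why: Nickel-catalysed hydroalumination with the dppp ligand should place aluminium on the internal alkyne carbon (Markovnikov sense), and NBS exchanges the C–Al bond for C–Br.

Step 14
Reactants: 26 2-bromoalkene
Product: 27 benzylic alcohol
Conditions: Bu4NF, AcOH (1 equiv each), THF, 0 → 23 °C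
Reagents that add atoms: none
Why: Fluoride-induced cleavage of the silyl ether, buffered with acetic acid so that the 1-bromovinyl group is not dehydrobrominated by basic fluoride.

Step 15
Reactants: 27 benzylic alcohol
Product: 28 benzylic bromide
Conditions: CBr4, PPh3, CH2Cl2, 0 °C
Reagents that add atoms: tetrabromomethane, BrC(Br)(Br)Br
Why: Appel bromination converts the primary benzylic alcohol under neutral conditions that spare the acid-sensitive dihydrofurans.

Step 16
Reactants: 29 2,4-dimethoxyphenylacetic acid; 30 (R)-4-benzyl-2-oxazolidinone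
Product: 32 (R)-4-benzyl-3-[2-(2,4-dimethoxyphenyl)acetyl]oxazolidin-2-one, via mixed anhydride 31 (not isolated)
Conditions: t-BuCOCl, Et3N, THF, −20 °C; then 30, LiCl, 23 °C
Reagents that add atoms: none
Why: N-acylation of the oxazolidinone through the mixed pivalic anhydride.

Step 17
Reactants: 28 benzylic bromide; 32 (R)-4-benzyl-3-[2-(2,4-dimethoxyphenyl)acetyl]oxazolidin-2-one
Product: 34 alkylated imide, via sodium enolate 33 (not isolated)
Conditions: NaN(SiMe3)2, THF, −78 °C; then 28, −78 → −20 °C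
Reagents that add atoms: none
Why: Evans alkylation, in which the chelated Z enolate should be benzylated on the face opposite the benzyl group of the auxiliary and so set C-c (R in 34, as in 50).

Step 18
Reactants: 34 alkylated imide
Product: 35 primary alcohol
Conditions: LiBH4, MeOH, Et2O, 0 °C
Reagents that add atoms: none
Why: Reductive cleavage of the imide releases the auxiliary and gives the alcohol without touching C-c.

Step 19
Reactants: 35 primary alcohol
Product: 36 α-aryl aldehyde
Conditions: Dess–Martin periodinane, NaHCO3, CH2Cl2, 0 °C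
Reagents that add atoms: none
Why: Dess–Martin oxidation under buffered conditions gives the aldehyde, which is used at once because C-c is now enolisable.

Step 20
Reactants: 36 α-aryl aldehyde
Product: 37 bromo diene
Conditions: Ph3PCH3Br, KN(SiMe3)2, THF, −78 → 0 °C
Reagents that add atoms: methyltriphenylphosphonium bromide, C[P+](c1ccccc1)(c1ccccc1)c1ccccc1.[Br-]
Why: Wittig methylenation with the lithium-free ylide at low temperature should outrun enolisation of the α-aryl aldehyde.

Step 21
Reactants: 37 bromo diene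
Product: 39 α-methylene ketone, via dienyl ether 38 (not isolated)
Conditions: tributyl(1-ethoxyvinyl)stannane, Pd(PPh3)4 (5 mol %), CuI (10 mol %), DMF, 60 °C; then 0.5 M HCl, THF, 0 °C
Reagents that add atoms: tributyl(1-ethoxyvinyl)stannane, CCCC[Sn](CCCC)(CCCC)C(=C)OCC; water, O
Why: Stille coupling of the alkenyl bromide with the acetyl-anion equivalent and brief hydrolysis of the resulting enol ether should give the 3-oxobut-1-en-2-yl group on C-b.

Step 22
Reactants: 39 α-methylene ketone
Product: 40 cycloheptenyl methyl ketone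
Conditions: second-generation Hoveyda–Grubbs catalyst RuCl2(SIMes)(=CH-C6H4-2-O-i-Pr) (10 mol %), 1,4-benzoquinone (20 mol %), toluene (2 mM), 80 °C
Reagents that add atoms: none
Why: Ring-closing metathesis, in which ruthenium loads onto the monosubstituted alkene and closes onto the 1,1-disubstituted enone alkene, the ortho relationship of the two arms on ring A favouring the seven-membered ring.

Step 23
Reactants: 40 cycloheptenyl methyl ketone
Product: 43 cycloheptenyl diazomethyl ketone, via lithium enolate 41 (not isolated), via trifluoroacetyl diketone 42 (not isolated)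
Conditions: LiN(SiMe3)2, THF, −78 °C; CF3CO2CH2CF3; then MsN3, Et3N, H2O, MeCN, 23 °C
Reagents that add atoms: methanesulfonyl azide, CS(=O)(=O)N=[N+]=[N-]
Why: Detrifluoroacetylative diazo transfer, in which kinetic deprotonation of the methyl group, trifluoroacetylation and reaction of the activated diketone with the sulfonyl azide should give the diazo ketone without enolisation towards C-c.

Step 24
Reactants: 43 cycloheptenyl diazomethyl ketone; 44 ethoxyacetylene
Product: 49 ring-B monoethyl ether phenol, via vinylketene 45 (not isolated), via vinylcyclobutenone 46 (not isolated), via dienylketene 47 (not isolated), via cyclohexadienone 48 (not isolated)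
Conditions: 44 (5 equiv), hν (medium-pressure Hg lamp, Pyrex filter), ClCH2CH2Cl, 25 °C; then 80 °C
Reagents that add atoms: none
Why: Irradiation expels dinitrogen from 43 and ring carbon C-f migrates to the diazo carbon (Wolff rearrangement), giving vinylketene 45 whose vinyl unit is the C-f=C-k bond; the nucleophilic CH terminus of 44 adds to the ketene carbonyl carbon and the (2+2) adduct 46 opens by four-electron electrocyclic ring opening to dienylketene 47. Ring B is closed by six-electron electrocyclisation of 47, which joins the ketene carbon to C-k, and tautomerisation of dienone 48 gives phenol 49. The closest known reaction is the photochemical Wolff variant of the Danheiser benzannulation of α-diazo enones with alkoxyalkynes. No stereocentre is created, and the transient tetrahedral centres of 46 and 48 are erased on aromatisation. The step needs regiocontrol in the ketene–alkyne union (ethoxy on C-h, hydroxyl on C-j), which the polarisation of the ynol ether secures, and the neutral conditions should leave the allylic, benzylic centres C-b and C-c and both dihydrofurans untouched.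

Step 25
Reactants: 49 ring-B monoethyl ether phenol
Product: 50 CNP0283541.1
Conditions: BBr3 (excess), CH2Cl2, −78 → 0 °C; then MeOH, H2O
Reagents that add atoms: none
Why: Lewis-acid cleavage of the seven methyl ethers and the ethyl ether by BBr3, in which any reversible opening of a dihydrofuran C–O bond should reclose to the trans ring already present.

Compound list

1 | 3,5-dihydroxybenzyl alcohol | OCc1cc(O)cc(O)c1 | starting material
2 | 4-methoxybenzyl chloride | COc1ccc(CCl)cc1 | starting material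
3 | [3,5-bis(4-methoxybenzyloxy)phenyl]methanol | OCc1cc(OCc2ccc(OC)cc2)cc(OCc2ccc(OC)cc2)c1 | intermediate
4 | {[3,5-bis(4-methoxybenzyloxy)phenyl]methoxy}triisopropylsilane | CC(C)[Si](OCc1cc(OCc2ccc(OC)cc2)cc(OCc2ccc(OC)cc2)c1)(C(C)C)C(C)C | intermediate
5 | {[2,6-dibromo-3,5-bis(4-methoxybenzyloxy)phenyl]methoxy}triisopropylsilane | CC(C)[Si](OCc1c(Br)c(OCc2ccc(OC)cc2)cc(OCc2ccc(OC)cc2)c1Br)(C(C)C)C(C)C | intermediate
6 | 3,5-dimethoxybenzoyl chloride | COc1cc(OC)cc(c1)C(Cl)=O | starting material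
7 | aryllithium: 5 with one bromine exchanged for lithium (not isolated) | CC(C)[Si](OCc1c(Br)c(OCc2ccc(OC)cc2)cc(OCc2ccc(OC)cc2)c1[Li])(C(C)C)C(C)C | intermediate
8 | [3-bromo-4,6-bis(4-methoxybenzyloxy)-2-(triisopropylsilyloxymethyl)phenyl](3,5-dimethoxyphenyl)methanone | CC(C)[Si](OCc1c(Br)c(OCc2ccc(OC)cc2)cc(OCc2ccc(OC)cc2)c1C(=O)c1cc(OC)cc(OC)c1)(C(C)C)C(C)C | intermediate
9 | [3-bromo-6-hydroxy-4-(4-methoxybenzyloxy)-2-(triisopropylsilyloxymethyl)phenyl](3,5-dimethoxyphenyl)methanone | CC(C)[Si](OCc1c(Br)c(OCc2ccc(OC)cc2)cc(O)c1C(=O)c1cc(OC)cc(OC)c1)(C(C)C)C(C)C | intermediate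
10 | 2,4-dimethoxybenzyl alcohol | COc1ccc(CO)c(OC)c1 | starting material
11 | [3-bromo-6-(2,4-dimethoxybenzyloxy)-4-(4-methoxybenzyloxy)-2-(triisopropylsilyloxymethyl)phenyl](3,5-dimethoxyphenyl)methanone | CC(C)[Si](OCc1c(Br)c(OCc2ccc(OC)cc2)cc(OCc2ccc(OC)cc2OC)c1C(=O)c1cc(OC)cc(OC)c1)(C(C)C)C(C)C | intermediate
12 | hydrazone of 11 (C=N–NH2 in place of C=O) | CC(C)[Si](OCc1c(Br)c(OCc2ccc(OC)cc2)cc(OCc2ccc(OC)cc2OC)c1C(=NN)c1cc(OC)cc(OC)c1)(C(C)C)C(C)C | intermediate
13 | diaryldiazomethane (C=N2 in place of C=O of 11; not isolated) | CC(C)[Si](OCc1c(Br)c(OCc2ccc(OC)cc2)cc(OCc2ccc(OC)cc2OC)c1C(=[N+]=[N-])c1cc(OC)cc(OC)c1)(C(C)C)C(C)C | intermediate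
14 | (2R,3S)-5-bromo-2-(2,4-dimethoxyphenyl)-3-(3,5-dimethoxyphenyl)-6-(4-methoxybenzyloxy)-4-(triisopropylsilyloxymethyl)-2,3-dihydrobenzofuran, cis (C-e R, C-d S; not isolated) | COc1ccc(COc2cc3c(c(CO[Si](C(C)C)(C(C)C)C(C)C)c2Br)[C@H](c2cc(OC)cc(OC)c2)[C@H](c2ccc(OC)cc2OC)O3)cc1 | intermediate
15 | (2S,3S)-5-bromo-2-(2,4-dimethoxyphenyl)-3-(3,5-dimethoxyphenyl)-6-(4-methoxybenzyloxy)-4-(triisopropylsilyloxymethyl)-2,3-dihydrobenzofuran, trans (C-e S, C-d S) | COc1ccc(COc2cc3c(c(CO[Si](C(C)C)(C(C)C)C(C)C)c2Br)[C@H](c2cc(OC)cc(OC)c2)[C@@H](c2ccc(OC)cc2OC)O3)cc1 | intermediate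
16 | dimethyl oxalate | COC(=O)C(=O)OC | starting material
17 | aryllithium: 15 with bromine exchanged for lithium (not isolated) | COc1ccc(COc2cc3c(c(CO[Si](C(C)C)(C(C)C)C(C)C)c2[Li])[C@H](c2cc(OC)cc(OC)c2)[C@@H](c2ccc(OC)cc2OC)O3)cc1 | intermediate
18 | aryl glyoxylate: 15 with C(=O)CO2Me in place of Br | COc1ccc(COc2cc3c(c(CO[Si](C(C)C)(C(C)C)C(C)C)c2C(=O)C(=O)OC)[C@H](c2cc(OC)cc(OC)c2)[C@@H](c2ccc(OC)cc2OC)O3)cc1 | intermediate
19 | tosylhydrazone of the keto group of 18 (not isolated) | COc1ccc(COc2cc3c(c(CO[Si](C(C)C)(C(C)C)C(C)C)c2C(=NNS(=O)(=O)c2ccc(C)cc2)C(=O)OC)[C@H](c2cc(OC)cc(OC)c2)[C@@H](c2ccc(OC)cc2OC)O3)cc1 | intermediate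
20 | methyl aryl(diazo)acetate: 15 with C(=N2)CO2Me in place of Br | COc1ccc(COc2cc3c(c(CO[Si](C(C)C)(C(C)C)C(C)C)c2C(=[N+]=[N-])C(=O)OC)[C@H](c2cc(OC)cc(OC)c2)[C@@H](c2ccc(OC)cc2OC)O3)cc1 | intermediate
21 | bis(dihydrofuran) methyl ester, dihydrofuran 1 cis: CO2Me on C-b, 4-methoxyphenyl on C-a, CH2OSi(i-Pr)3 on C-t; C-a R, C-b S, C-d S, C-e S (not isolated) | COc1ccc([C@@H]2Oc3cc4c(c(CO[Si](C(C)C)(C(C)C)C(C)C)c3[C@@H]2C(=O)OC)[C@H](c2cc(OC)cc(OC)c2)[C@@H](c2ccc(OC)cc2OC)O4)cc1 | intermediate
22 | bis(dihydrofuran) methyl ester, both dihydrofurans trans; C-a R, C-b R, C-d S, C-e S | COc1ccc([C@@H]2Oc3cc4c(c(CO[Si](C(C)C)(C(C)C)C(C)C)c3[C@H]2C(=O)OC)[C@H](c2cc(OC)cc(OC)c2)[C@@H](c2ccc(OC)cc2OC)O4)cc1 | intermediate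
23 | aldehyde: 22 with CHO on C-b (not isolated) | COc1ccc([C@@H]2Oc3cc4c(c(CO[Si](C(C)C)(C(C)C)C(C)C)c3[C@H]2C=O)[C@H](c2cc(OC)cc(OC)c2)[C@@H](c2ccc(OC)cc2OC)O4)cc1 | intermediate
24 | alkyne: 22 with ethynyl on C-b | COc1ccc([C@@H]2Oc3cc4c(c(CO[Si](C(C)C)(C(C)C)C(C)C)c3[C@H]2C#C)[C@H](c2cc(OC)cc(OC)c2)[C@@H](c2ccc(OC)cc2OC)O4)cc1 | intermediate
25 | alkenylalane: 1-(diisobutylalumanyl)vinyl on C-b (not isolated) | COc1ccc([C@@H]2Oc3cc4c(c(CO[Si](C(C)C)(C(C)C)C(C)C)c3[C@H]2C(=C)[Al](CC(C)C)CC(C)C)[C@H](c2cc(OC)cc(OC)c2)[C@@H](c2ccc(OC)cc2OC)O4)cc1 | intermediate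
26 | 2-bromoalkene: 1-bromovinyl on C-b, CH2OSi(i-Pr)3 on C-t | COc1ccc([C@@H]2Oc3cc4c(c(CO[Si](C(C)C)(C(C)C)C(C)C)c3[C@H]2C(Br)=C)[C@H](c2cc(OC)cc(OC)c2)[C@@H](c2ccc(OC)cc2OC)O4)cc1 | intermediate
27 | benzylic alcohol: 26 with CH2OH on C-t | COc1ccc([C@@H]2Oc3cc4c(c(CO)c3[C@H]2C(Br)=C)[C@H](c2cc(OC)cc(OC)c2)[C@@H](c2ccc(OC)cc2OC)O4)cc1 | intermediate
28 | benzylic bromide: 26 with CH2Br on C-t | COc1ccc([C@@H]2Oc3cc4c(c(CBr)c3[C@H]2C(Br)=C)[C@H](c2cc(OC)cc(OC)c2)[C@@H](c2ccc(OC)cc2OC)O4)cc1 | intermediate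
29 | 2,4-dimethoxyphenylacetic acid | COc1ccc(CC(O)=O)c(OC)c1 | starting material
30 | (R)-4-benzyl-2-oxazolidinone | O=C1N[C@H](Cc2ccccc2)CO1 | starting material
31 | mixed anhydride of 29 and pivalic acid (not isolated) | COc1ccc(CC(=O)OC(=O)C(C)(C)C)c(OC)c1 | intermediate
32 | (R)-4-benzyl-3-[2-(2,4-dimethoxyphenyl)acetyl]oxazolidin-2-one | COc1ccc(CC(=O)N2[C@H](Cc3ccccc3)COC2=O)c(OC)c1 | intermediate
33 | sodium Z enolate of 32 (not isolated) | COc1ccc(/C=C(\[O-])N2[C@H](Cc3ccccc3)COC2=O)c(OC)c1.[Na+] | intermediate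
34 | alkylated imide: C-t–CH2–C-c(H)(2,4-dimethoxyphenyl)–C(=O)–oxazolidinone, C-c R, 1-bromovinyl on C-b | COc1ccc([C@@H]2Oc3cc4c(c(C[C@H](c5ccc(OC)cc5OC)C(=O)N5[C@H](Cc6ccccc6)COC5=O)c3[C@H]2C(Br)=C)[C@H](c2cc(OC)cc(OC)c2)[C@@H](c2ccc(OC)cc2OC)O4)cc1 | intermediate
35 | primary alcohol: C-t–CH2–C-c(H)(2,4-dimethoxyphenyl)–CH2OH | COc1ccc([C@@H]2Oc3cc4c(c(C[C@H](c5ccc(OC)cc5OC)CO)c3[C@H]2C(Br)=C)[C@H](c2cc(OC)cc(OC)c2)[C@@H](c2ccc(OC)cc2OC)O4)cc1 | intermediate
36 | α-aryl aldehyde: C-t–CH2–C-c(H)(2,4-dimethoxyphenyl)–CHO | COc1ccc([C@@H]2Oc3cc4c(c(C[C@H](c5ccc(OC)cc5OC)C=O)c3[C@H]2C(Br)=C)[C@H](c2cc(OC)cc(OC)c2)[C@@H](c2ccc(OC)cc2OC)O4)cc1 | intermediate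
37 | bromo diene: C-t–CH2–C-c(H)(2,4-dimethoxyphenyl)–CH=CH2 and 1-bromovinyl on C-b | COc1ccc([C@@H]2Oc3cc4c(c(C[C@H](c5ccc(OC)cc5OC)C=C)c3[C@H]2C(Br)=C)[C@H](c2cc(OC)cc(OC)c2)[C@@H](c2ccc(OC)cc2OC)O4)cc1 | intermediate
38 | dienyl ether: 3-ethoxybuta-1,3-dien-2-yl on C-b (not isolated) | COc1ccc([C@@H]2Oc3cc4c(c(C[C@H](c5ccc(OC)cc5OC)C=C)c3[C@H]2C(=C)C(OCC)=C)[C@H](c2cc(OC)cc(OC)c2)[C@@H](c2ccc(OC)cc2OC)O4)cc1 | intermediate
39 | α-methylene ketone: 3-oxobut-1-en-2-yl on C-b | COc1ccc([C@@H]2Oc3cc4c(c(C[C@H](c5ccc(OC)cc5OC)C=C)c3[C@H]2C(=C)C(C)=O)[C@H](c2cc(OC)cc(OC)c2)[C@@H](c2ccc(OC)cc2OC)O4)cc1 | intermediate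
40 | cycloheptenyl methyl ketone: seven-membered ring C-t–CH2–C-c–C-k(H)=C-f(COCH3)–C-b–C-u, all five centres as in 50 | COc1ccc([C@@H]2Oc3cc4c(c5c3[C@H]2C(C(C)=O)=C[C@@H](c2ccc(OC)cc2OC)C5)[C@H](c2cc(OC)cc(OC)c2)[C@@H](c2ccc(OC)cc2OC)O4)cc1 | intermediate
41 | lithium enolate of 40 on the methyl side (not isolated) | COc1ccc([C@@H]2Oc3cc4c(c5c3[C@H]2C(C(=C)[O-])=C[C@@H](c2ccc(OC)cc2OC)C5)[C@H](c2cc(OC)cc(OC)c2)[C@@H](c2ccc(OC)cc2OC)O4)cc1.[Li+] | intermediate
42 | trifluoroacetyl diketone: 4,4,4-trifluoro-1,3-dioxobutyl on C-f (not isolated) | COc1ccc([C@@H]2Oc3cc4c(c5c3[C@H]2C(C(=O)CC(=O)C(F)(F)F)=C[C@@H](c2ccc(OC)cc2OC)C5)[C@H](c2cc(OC)cc(OC)c2)[C@@H](c2ccc(OC)cc2OC)O4)cc1 | intermediate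
43 | cycloheptenyl diazomethyl ketone: COCHN2 on C-f | COc1ccc([C@@H]2Oc3cc4c(c5c3[C@H]2C(C(=O)C=[N+]=[N-])=C[C@@H](c2ccc(OC)cc2OC)C5)[C@H](c2cc(OC)cc(OC)c2)[C@@H](c2ccc(OC)cc2OC)O4)cc1 | intermediate
44 | ethoxyacetylene | C#COCC | starting material
45 | vinylketene: CH=C=O on C-f (not isolated) | COc1ccc([C@@H]2Oc3cc4c(c5c3[C@H]2C(C=C=O)=C[C@@H](c2ccc(OC)cc2OC)C5)[C@H](c2cc(OC)cc(OC)c2)[C@@H](c2ccc(OC)cc2OC)O4)cc1 | intermediate
46 | vinylcyclobutenone: 2-ethoxy-4-oxocyclobut-2-en-1-yl on C-f, ring carbon bonded to C-f in both configurations (not isolated) | COc1ccc([C@@H]2Oc3cc4c(c5c3[C@H]2C(C6C(=O)C=C6OCC)=C[C@@H](c2ccc(OC)cc2OC)C5)[C@H](c2cc(OC)cc(OC)c2)[C@@H](c2ccc(OC)cc2OC)O4)cc1 | intermediate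
47 | dienylketene: C-f–CH=C(OEt)–CH=C=O (not isolated) | COc1ccc([C@@H]2Oc3cc4c(c5c3[C@H]2C(C=C(OCC)C=C=O)=C[C@@H](c2ccc(OC)cc2OC)C5)[C@H](c2cc(OC)cc(OC)c2)[C@@H](c2ccc(OC)cc2OC)O4)cc1 | intermediate
48 | cyclohexa-2,4-dienone: ring B before tautomerisation, C=O at C-j, C-k tetrahedral in either configuration (not isolated) | COc1ccc([C@@H]2Oc3cc4c(c5c3[C@H]2C6=CC(OCC)=CC(=O)C6[C@@H](c2ccc(OC)cc2OC)C5)[C@H](c2cc(OC)cc(OC)c2)[C@@H](c2ccc(OC)cc2OC)O4)cc1 | intermediate
49 | ring-B phenol: OEt on C-h, OH on C-j, seven methyl ethers, all five centres as in 50 | COc1ccc([C@@H]2Oc3cc4c(c5c3[C@H]2c2cc(OCC)cc(O)c2[C@@H](c2ccc(OC)cc2OC)C5)[C@H](c2cc(OC)cc(OC)c2)[C@@H](c2ccc(OC)cc2OC)O4)cc1 | intermediate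
50 | CNP0283541.1 (C-a R, C-b R, C-c R, C-d S, C-e S) | Oc1ccc([C@@H]2Oc3cc4c(c5c3[C@H]2c2cc(O)cc(O)c2[C@@H](c2ccc(O)cc2O)C5)[C@H](c2cc(O)cc(O)c2)[C@@H](c2ccc(O)cc2O)O4)cc1 | target

Total step count: 25. Longest linear sequence: 24 steps (steps 1–15 and 17–25; step 16 prepares the auxiliary-bearing partner).

Steps most likely to fail

Step 24. The lamp output may be absorbed by the seven alkoxyarenes rather than by the diazo ketone. The carbene left after nitrogen loss may also insert into the allylic C–H bonds at C-b and C-c or add to an arene before C-f migrates, so that too little vinylketene reaches the alkyne. The fallback sets out from 43 and comes back at 49. 43 is rearranged in the dark with PhCO2Ag and Et3N in aqueous dioxane (Arndt–Eistert conditions) to the β,γ-unsaturated homologous acid F1. Oxalyl chloride with a trace of DMF gives the acid chloride F2. Slow addition of Et3N to F2 and excess 44 in toluene at 80 °C generates vinylketene 45 by dehydrochlorination, and 45 runs through 46, 47 and 48 to 49. Ring B is then grown from an acid chloride and base, with no light and no free carbene.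

Step 8. Rhodium may engage the diazo carbon only slowly because both ortho positions on ring A are occupied, so azine formation and carbene dimerisation can overtake insertion, and the twisted aryl group may weaken facial discrimination by the catalyst. The fallback sets out from 9 and comes back at 15. NaBH4 reduces 9 to the ortho-hydroxybenzhydrol F3. 10 is converted with Me2S and HBF4·OEt2 into the sulfonium salt F4. Cs2CO3 in MeCN at 50 °C generates the ortho-quinone methide from F3 and the ylide from F4; their (4+1) annulation (conjugate addition at C-d, then displacement of Me2S by the phenoxide at C-e) gives the racemic trans-dihydrobenzofuran F5. Preparative chromatography on a chiral stationary phase isolates 15, at the cost of half the material. Steps 6 and 7 are then not needed.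

Step 22. Ring closure onto the electron-poor, doubly substituted alkene may be slower than cross-metathesis between the terminal alkenes of two molecules, or slower than ruthenium hydride migration of the terminal double bond into conjugation with the aryl group. The fallback sets out from 37 and comes back at 40. CrCl2 with catalytic NiCl2 in DMF couples 37 with acetaldehyde (Nozaki–Hiyama–Kishi reaction) to the allylic alcohol F6, a mixture of carbinol epimers. Second-generation Grubbs catalyst closes F6, whose 1,1-disubstituted alkene is electron-rich and carries an activating allylic hydroxyl group, to the cycloheptenyl carbinol F7. Dess–Martin periodinane oxidises F7 to 40, so step 21 is replaced as well.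

Further compounds

F1 | step 24 | homologous β,γ-unsaturated acid: CH2CO2H on C-f of the cycloheptene | COc1ccc([C@@H]2Oc3cc4c(c5c3[C@H]2C(CC(O)=O)=C[C@@H](c2ccc(OC)cc2OC)C5)[C@H](c2cc(OC)cc(OC)c2)[C@@H](c2ccc(OC)cc2OC)O4)cc1
F2 | step 24 | acid chloride of F1 | COc1ccc([C@@H]2Oc3cc4c(c5c3[C@H]2C(CC(Cl)=O)=C[C@@H](c2ccc(OC)cc2OC)C5)[C@H](c2cc(OC)cc(OC)c2)[C@@H](c2ccc(OC)cc2OC)O4)cc1
F3 | step 8 | ortho-hydroxybenzhydrol: 9 with CH(OH) in place of C=O, both carbinol configurations | CC(C)[Si](OCc1c(Br)c(OCc2ccc(OC)cc2)cc(O)c1C(O)c1cc(OC)cc(OC)c1)(C(C)C)C(C)C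
F4 | step 8 | (2,4-dimethoxybenzyl)dimethylsulfonium tetrafluoroborate | COc1ccc(C[S+](C)C)c(OC)c1.F[B-](F)(F)F
F5 | step 8 | racemic trans-dihydrobenzofuran bromide (15 and its enantiomer) | COc1ccc(COc2cc3c(c(CO[Si](C(C)C)(C(C)C)C(C)C)c2Br)[C@H](c2cc(OC)cc(OC)c2)[C@@H](c2ccc(OC)cc2OC)O3)cc1.COc1ccc(COc2cc3c(c(CO[Si](C(C)C)(C(C)C)C(C)C)c2Br)[C@@H](c2cc(OC)cc(OC)c2)[C@H](c2ccc(OC)cc2OC)O3)cc1
F6 | step 22 | allylic alcohol: 3-hydroxybut-1-en-2-yl on C-b of 37, both carbinol configurations | COc1ccc([C@@H]2Oc3cc4c(c(C[C@H](c5ccc(OC)cc5OC)C=C)c3[C@H]2C(=C)C(C)O)[C@H](c2cc(OC)cc(OC)c2)[C@@H](c2ccc(OC)cc2OC)O4)cc1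
F7 | step 22 | cycloheptenyl carbinol: 1-hydroxyethyl on C-f, both carbinol configurations | COc1ccc([C@@H]2Oc3cc4c(c5c3[C@H]2C(C(C)O)=C[C@@H](c2ccc(OC)cc2OC)C5)[C@H](c2cc(OC)cc(OC)c2)[C@@H](c2ccc(OC)cc2OC)O4)cc1
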